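**Retrosynthetic overview**
- Last bond: a B-alkyl Suzuki coupling joins the side-chain terminus to a 3-bromobutenolide. This butenolide is the only ring; it is made first, on a side branch, from furfural (oxidative loss of furan aromaticity, then bromination) and attached last.
- The hydroxymethyl centre is set late by catalyst-controlled organo-SOMO α-allylation of an aldehyde, then reduction; the allyl group becomes the tether to the butenolide.
- The (Z)-allylic alcohol arm comes from a B-alkyl Suzuki coupling of a vinyl group with (Z)-3-iodo-2-methylprop-2-en-1-ol.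
- Key step: copper-catalysed enantioselective SN2′ alkylation that desymmetrises (E)-1,4-dibromobut-2-ene with an acetal-bearing Grignard reagent. It sets the acetoxymethyl centre and leaves CH2Br (→ CH2OAc) and vinyl as handles.
- The order keeps only one terminal alkene in the molecule at any time, so the acetal carried by the Grignard reagent is the only protecting group.

Assumption: the four starting materials and all reagents (both enantiomers of Taniaphos and of the imidazolidinone catalyst) are bought; the catalyst enantiomer named is the one expected to give the stated configuration, to be confirmed on a model substrate.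

**Route**

Step 1
Reactants: 1 2-(4-bromobutyl)-1,3-dioxolane; 2 (E)-1,4-dibromobut-2-ene
Product: 4 (R)-2-[5-(bromomethyl)hept-6-en-1-yl]-1,3-dioxolane, via Grignard reagent 3 (not isolated)
Conditions: Mg, Et2O, rt; then 2, CuBr·SMe2 (2 mol%), Taniaphos (2.4 mol%, enantiomer giving R), CH2Cl2, −78 °C
Reagents that add atoms: none
Why: Copper-catalysed enantioselective allylic alkylation (anti-SN2′) of a Grignard reagent on the C2h-symmetric dibromide, a known reaction class for 1,4-dihalobut-2-enes, in which the chiral copper–Taniaphos complex selects the alkene face so that the new stereocentre (R) is catalyst-set, one bromide leaves, the other survives as the CH2Br handle, and the product, no longer allylic, cannot react a second time.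

Step 2
Reactants: 4 (R)-2-[5-(bromomethyl)hept-6-en-1-yl]-1,3-dioxolane
Product: 5 (R)-6-(1,3-dioxolan-2-yl)-2-ethenylhexyl acetate
Conditions: CsOAc (2 equiv), DMF, 50 °C
Reagents that add atoms: caesium acetate, CC(=O)[O-].[Cs+]
Why: SN2 displacement of the primary bromide by the weakly basic acetate, which keeps E2 to the 1,3-diene minor and does not touch the stereocentre.

Step 3
Reactants: 6 prop-2-yn-1-ol
Product: 8 (Z)-3-iodo-2-methylprop-2-en-1-ol, via alkenylmagnesium chelate 7 (not isolated)
Conditions: MeMgBr (3 equiv), CuI (10 mol%), THF, −10 °C to rt; then I2, −10 °C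
Reagents that add atoms: methylmagnesium bromide, C[Mg]Br; iodine, II
Why: Hydroxyl-directed copper-catalysed anti-carbomagnesiation of the propargylic alkoxide (Duboudin–Jousseaume reaction), in which methyl adds to C2, magnesium sits on C3 cis to CH2O in a five-membered chelate, and iodinolysis with retention gives only the Z iodide.

Step 4
Reactants: 5 (R)-6-(1,3-dioxolan-2-yl)-2-ethenylhexyl acetate; 8 (Z)-3-iodo-2-methylprop-2-en-1-ol
Product: 10 (2R,5Z)-2-[4-(1,3-dioxolan-2-yl)butyl]-7-hydroxy-6-methylhept-5-en-1-yl acetate, via alkylborane 9 (not isolated)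
Conditions: 9-BBN (1.3 equiv), THF, 0 °C to rt; then 8, Pd(dppf)Cl2 (5 mol%), AsPh3 (10 mol%), K3PO4 (3 equiv), H2O (10 equiv), DMF, rt
Reagents that add atoms: none
Why: Anti-Markovnikov hydroboration of the only C=C present, then B-alkyl Suzuki–Miyaura coupling with retention of the Z geometry of 8; the acetate, acetal and free hydroxyl tolerate 9-BBN and the phosphate base, and no stereocentre is formed or touched.

Step 5
Reactants: 10 (2R,5Z)-2-[4-(1,3-dioxolan-2-yl)butyl]-7-hydroxy-6-methylhept-5-en-1-yl acetate
Product: 11 (2R,5Z)-7-hydroxy-6-methyl-2-(5-oxopentyl)hept-5-en-1-yl acetate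
Conditions: TsOH·H2O (10 mol%), THF/H2O 4:1, 40 °C
Reagents that add atoms: water, O
Why: Acid-catalysed acetal hydrolysis under conditions mild enough to leave the acetate, the allylic alcohol and the remote stereocentre untouched.

Step 6
Reactants: 11 (2R,5Z)-7-hydroxy-6-methyl-2-(5-oxopentyl)hept-5-en-1-yl acetate
Product: 13 (2R,5Z)-7-hydroxy-2-[(4S)-4-(hydroxymethyl)hept-6-en-1-yl]-6-methylhept-5-en-1-yl acetate, via α-allyl aldehyde 12 (not isolated)
Conditions: allylSiMe3 (2.5 equiv), (2R,5R)-5-benzyl-2-tert-butyl-3-methylimidazolidin-4-one·TFA (20 mol%), (NH4)2Ce(NO3)6 (2 equiv), NaHCO3 (2 equiv), DME, −20 °C; then NaBH4, EtOH, 0 °C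
Reagents that add atoms: allyltrimethylsilane, C=CC[Si](C)(C)C
Why: Organo-SOMO α-allylation of an aldehyde followed by in situ borohydride reduction, in which the enamine of 11 is oxidised by tetravalent cerium to a radical cation with one face shielded by the catalyst benzyl group, the allylsilane adds to the open face and loses silicon after a second oxidation, so the new stereocentre (S) is catalyst-set independently of the remote centre (the mirror-image catalyst gives (R)-2-alkylpent-4-enals) and immediate reduction prevents epimerisation.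

Step 7
Reactants: 14 furfural
Product: 17 furan-2(5H)-one, via furan-2-yl formate 15 (not isolated), via furan-2(3H)-one 16 (not isolated)
Conditions: 30% H2O2, HCO2H, Me2NCH2CH2OH (cat.), K2CO3 (cat.), Na2SO4, CH2Cl2, reflux
Reagents that add atoms: hydrogen peroxide, OO
Why: Baeyer–Villiger oxidation of the formyl group by performic acid made in situ gives the furyl formate, whose hydrolysis and amine-mediated double-bond shift give the conjugated butenolide, the furan aromaticity being traded for the lactone carbonyl.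

Step 8
Reactants: 17 furan-2(5H)-one
Product: 19 α-bromobutenolide 3-bromofuran-2(5H)-one, via trans-dibromolactone 18 (not isolated)
Conditions: Br2, CH2Cl2, 0 °C to rt; then Et3N, 0 °C
Reagents that add atoms: bromine, BrBr
Why: Bromine addition to the enoate C=C followed by E1cB dehydrobromination (the acidic α-H is removed and the β-bromide leaves), the standard route to α-bromo enones.

Step 9
Reactants: 13 (2R,5Z)-7-hydroxy-2-[(4S)-4-(hydroxymethyl)hept-6-en-1-yl]-6-methylhept-5-en-1-yl acetate; 19 3-bromofuran-2(5H)-one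
Product: 21 (2R,5Z)-7-hydroxy-2-[(4S)-4-(hydroxymethyl)-7-(2-oxo-2,5-dihydrofuran-3-yl)heptyl]-6-methylhept-5-en-1-yl acetate, via alkylborane 20 (not isolated)
Conditions: 9-BBN (4 equiv), THF, rt; then K3PO4 (3 equiv), H2O (10 equiv), 19 (1.5 equiv), Pd(dppf)Cl2 (10 mol%), AsPh3 (20 mol%), DMF, rt
Reagents that add atoms: none
Why: Chemoselective hydroboration of the terminal alkene (the trisubstituted alkene is inert to 9-BBN at rt; the excess covers the two hydroxyls) and B-alkyl Suzuki–Miyaura coupling with the α-bromo enoate as established for α-halo enones, with no stereocentre touched and no protecting group needed.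

**Compound list**
1 | 2-(4-bromobutyl)-1,3-dioxolane | BrCCCCC1OCCO1 | starting material
2 | (E)-1,4-dibromobut-2-ene | BrC/C=C/CBr | starting material
3 | [4-(1,3-dioxolan-2-yl)butyl]magnesium bromide | Br[Mg]CCCCC1OCCO1 | intermediate
4 | (R)-2-[5-(bromomethyl)hept-6-en-1-yl]-1,3-dioxolane | BrC[C@@H](C=C)CCCCC1OCCO1 | intermediate
5 | (R)-6-(1,3-dioxolan-2-yl)-2-ethenylhexyl acetate | CC(=O)OC[C@@H](C=C)CCCCC1OCCO1 | intermediate
6 | prop-2-yn-1-ol | C#CCO | starting material
7 | bromomagnesium (Z)-3-(bromomagnesio)-2-methylprop-2-en-1-olate (Mg cis to CH2O) | C/C(CO[Mg]Br)=C/[Mg]Br | intermediate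
8 | (Z)-3-iodo-2-methylprop-2-en-1-ol | C/C(CO)=C/I | intermediate
9 | 9-[(3S)-3-(acetoxymethyl)-7-(1,3-dioxolan-2-yl)heptyl]-9-borabicyclo[3.3.1]nonane (same spatial arrangement as 5; descriptor changes by the CIP rules only) | CC(=O)OC[C@@H](CCB1C2CCCC1CCC2)CCCCC1OCCO1 | intermediate
10 | (2R,5Z)-2-[4-(1,3-dioxolan-2-yl)butyl]-7-hydroxy-6-methylhept-5-en-1-yl acetate | CC(=O)OC[C@@H](CC/C=C(/C)CO)CCCCC1OCCO1 | intermediate
11 | (2R,5Z)-7-hydroxy-6-methyl-2-(5-oxopentyl)hept-5-en-1-yl acetate | CC(=O)OC[C@@H](CC/C=C(/C)CO)CCCCC=O | intermediate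
12 | (2R,5Z)-2-[(4S)-4-formylhept-6-en-1-yl]-7-hydroxy-6-methylhept-5-en-1-yl acetate | CC(=O)OC[C@@H](CC/C=C(/C)CO)CCC[C@H](C=O)CC=C | intermediate
13 | (2R,5Z)-7-hydroxy-2-[(4S)-4-(hydroxymethyl)hept-6-en-1-yl]-6-methylhept-5-en-1-yl acetate | CC(=O)OC[C@@H](CC/C=C(/C)CO)CCC[C@H](CO)CC=C | intermediate
14 | furfural (furan-2-carbaldehyde) | O=Cc1ccco1 | starting material
15 | furan-2-yl formate | O=COc1ccco1 | intermediate
16 | furan-2(3H)-one | O=C1CC=CO1 | intermediate
17 | furan-2(5H)-one | O=C1C=CCO1 | intermediate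
18 | trans-3,4-dibromooxolan-2-one (racemic) | O=C1OCC(Br)C1Br | intermediate
19 | 3-bromofuran-2(5H)-one | O=C1OCC=C1Br | intermediate
20 | (2R,5Z)-2-[(4R)-7-(9-borabicyclo[3.3.1]nonan-9-yl)-4-(hydroxymethyl)heptyl]-7-hydroxy-6-methylhept-5-en-1-yl acetate (same spatial arrangement as 13; descriptor changes by the CIP rules only) | CC(=O)OC[C@@H](CC/C=C(/C)CO)CCC[C@H](CO)CCCB1C2CCCC1CCC2 | intermediate
21 | (2R,5Z)-7-hydroxy-2-[(4S)-4-(hydroxymethyl)-7-(2-oxo-2,5-dihydrofuran-3-yl)heptyl]-6-methylhept-5-en-1-yl acetate | CC(=O)OC[C@@H](CC/C=C(/C)CO)CCC[C@H](CO)CCCC1=CCOC1=O | target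

**Step count**
Total steps: 9 (six in the main line, one for the vinyl iodide, two for the bromobutenolide).
Longest linear sequence: 6 steps (steps 1, 2, 4, 5, 6, 9) from 1.

**Steps most likely to fail, with fallbacks**

Step 1. The enantiomeric excess or the SN2′/SN2 ratio may drop with the acetal-bearing Grignard reagent. Fallback: set the same centre by enzymatic desymmetrisation of a prochiral diol instead of copper catalysis. Setting out from 1, alkylation of diethyl malonate (NaH, THF/DMF, 60 °C) gives diethyl 2-[4-(1,3-dioxolan-2-yl)butyl]propanedioate F1. Reduction with LiAlH4 (THF, 0 °C) gives the prochiral 2-[4-(1,3-dioxolan-2-yl)butyl]propane-1,3-diol F2. Lipase-catalysed monoacetylation (Burkholderia cepacia lipase, vinyl acetate; or hydrolysis of the diacetate if the acylation gives the antipode) gives (2R)-6-(1,3-dioxolan-2-yl)-2-(hydroxymethyl)hexyl acetate F3. Buffered Dess–Martin oxidation gives (2S)-6-(1,3-dioxolan-2-yl)-2-formylhexyl acetate F4. Wittig methylenation (Ph3P=CH2, THF, −78 °C) gives 5, where the route is rejoined; steps 1 and 2 are replaced.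

Step 6. The tetravalent-cerium oxidant may attack the free allylic alcohol of 11, and the selectivity (typically about 90–95% ee on simple aldehydes) is untested on this substrate. Fallback: allylate before the sensitive arm exists and mask the new allyl group while that arm is coupled. Setting out from 5, acetal hydrolysis (TsOH·H2O, THF/H2O) gives (2R)-2-ethenyl-7-oxoheptyl acetate F5. The same organo-SOMO allylation and NaBH4 reduction give (2R,6S)-2-ethenyl-6-(hydroxymethyl)non-8-en-1-yl acetate F6. Iodoetherification (I2, NaHCO3, MeCN, 0 °C) ties the hydroxyl and the allyl group together as (2R)-2-ethenyl-5-[(3S)-5-(iodomethyl)oxolan-3-yl]pentyl acetate F7, a mixture of epimers at oxolane C5 that is of no consequence. 9-BBN and then 8 under the conditions of step 4 give (2R,5Z)-7-hydroxy-2-{3-[(3S)-5-(iodomethyl)oxolan-3-yl]propyl}-6-methylhept-5-en-1-yl acetate F8. Zn dust in AcOH/THF reopens the ring and gives 13, where the route is rejoined.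

Step 9. The α-bromobutenolide is base-sensitive, and B-alkyl coupling to it rests on the α-halo enone analogy. Fallback: build the butenolide on the alkene instead of coupling a preformed one. Setting out from 13, ruthenium-catalysed alkene–alkyne coupling (CpRu(cod)Cl, MeOH, reflux; Alder-ene type) with ethyl 4-hydroxybut-2-ynoate, with lactonisation in the same pot, gives (2R,5Z)-7-hydroxy-2-[(4S,5E)-4-(hydroxymethyl)-7-(2-oxo-2,5-dihydrofuran-3-yl)hept-5-en-1-yl]-6-methylhept-5-en-1-yl acetate F9. Selective hydrogenation of the disubstituted alkene (RhCl(PPh3)3, H2 1 atm, benzene/EtOH) gives 21.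

**Further compounds**
F1 | step 1 | diethyl 2-[4-(1,3-dioxolan-2-yl)butyl]propanedioate | CCOC(=O)C(CCCCC1OCCO1)C(=O)OCC
F2 | step 1 | 2-[4-(1,3-dioxolan-2-yl)butyl]propane-1,3-diol | OCC(CO)CCCCC1OCCO1
F3 | step 1 | (2R)-6-(1,3-dioxolan-2-yl)-2-(hydroxymethyl)hexyl acetate | CC(=O)OC[C@@H](CO)CCCCC1OCCO1
F4 | step 1 | (2S)-6-(1,3-dioxolan-2-yl)-2-formylhexyl acetate | CC(=O)OC[C@@H](C=O)CCCCC1OCCO1
F5 | step 6 | (2R)-2-ethenyl-7-oxoheptyl acetate | CC(=O)OC[C@@H](C=C)CCCCC=O
F6 | step 6 | (2R,6S)-2-ethenyl-6-(hydroxymethyl)non-8-en-1-yl acetate | CC(=O)OC[C@@H](C=C)CCC[C@H](CO)CC=C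
F7 | step 6 | (2R)-2-ethenyl-5-[(3S)-5-(iodomethyl)oxolan-3-yl]pentyl acetate | CC(=O)OC[C@@H](C=C)CCC[C@H](CO1)CC1CI
F8 | step 6 | (2R,5Z)-7-hydroxy-2-{3-[(3S)-5-(iodomethyl)oxolan-3-yl]propyl}-6-methylhept-5-en-1-yl acetate | CC(=O)OC[C@@H](CC/C=C(/C)CO)CCC[C@H](CO1)CC1CI
F9 | step 9 | (2R,5Z)-7-hydroxy-2-[(4S,5E)-4-(hydroxymethyl)-7-(2-oxo-2,5-dihydrofuran-3-yl)hept-5-en-1-yl]-6-methylhept-5-en-1-yl acetate | CC(=O)OC[C@@H](CC/C=C(/C)CO)CCC[C@H](CO)/C=C/CC1=CCOC1=O
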